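**Retrosynthetic overview**

1. Target 16 ⇐ PMB ether 14 (DDQ) ⇐ C11=C12 by Julia–Kocienski union of ring sulfone 9 with side-chain aldehyde 12.
2. Aldehyde 12 ⇐ the C13–O bond: Pd-catalysed asymmetric allylic etherification of racemic isoprene monoepoxide 10 with 4-methoxybenzyl alcohol; this C–O bond formation sets C13.
3. Sulfone 9 ⇐ the C6–O and C17–O bonds, put onto ent-drimenyl sulfone 5 by allylic oxidation, Luche reduction anti to the axial methyls, SeO2 hydroxylation and acetylation.
4. Sulfone 5 ⇐ farnesyl sulfone 4 by one enantioselective proton-initiated bicyclisation (ring A closes first, ring B second; C5, C9, C10 set) ⇐ farnesol 1.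

**Assumptions**

- Labdane numbering is used for all ring compounds: C11 is the carbon on C9, C17 the carbon on C8, C20 the methyl on C10. PT = 1-phenyl-1H-tetrazol-5-yl, PMB = 4-methoxybenzyl.
- Step 3 calls for the catalyst antipode that gives 5, and the one named in step 8 is taken to give the drawn enantiomer; if a test run shows the opposite sense, the mirror-image catalyst is used.

**Route**

Step 1
Reactants: 1 (2E,6E)-farnesol
Product: 2 (2E,6E)-farnesyl PT sulfide
Conditions: 1-phenyl-1H-tetrazole-5-thiol, PPh3, DIAD, THF, 0 °C to rt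
Reagents that add atoms: 1-phenyl-1H-tetrazole-5-thiol, Sc1nnnn1-c1ccccc1
Why: Mitsunobu thioetherification displaces the activated primary allylic oxygen by the acidic thiol in an SN2 sense, leaving both E-alkenes untouched; no stereocentre is formed.

Step 2
Reactants: 2 (2E,6E)-farnesyl PT sulfide
Product: 4 (2E,6E)-farnesyl PT sulfone, via farnesyl PT sulfoxide 3 (not isolated)
Conditions: (NH4)6Mo7O24·4H2O (10 mol %), 30% H2O2, EtOH, 0 °C to rt
Reagents that add atoms: hydrogen peroxide, OO
Why: Molybdate–peroxo sulfide-to-sulfone oxidation is much faster at sulfur than epoxidation of the trisubstituted alkenes.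

Step 3
Reactants: 4 (2E,6E)-farnesyl PT sulfone
Product: 5 (5R,9R,10R)-ent-drim-7-en-11-yl PT sulfone (trans-decalin, C9 arm cis to C20)
Conditions: chiral confined imidodiphosphorimidate (IDPi) Brønsted acid (5 mol %), (CF3)3COH/CH2Cl2, −10 °C
Reagents that add atoms: none
Why: Proposed new method: a confined chiral imidodiphosphorimidate acid in perfluoro-tert-butanol should protonate only the terminal trisubstituted alkene of 4 (the 2,3-alkene is deactivated by the allylic sulfone), its chiral anion holds the chain in one chair–chair fold so that ring A and then ring B close by anti addition across the two E-alkenes (setting C5, C10 and C9 as the trans-decalin with the C9 arm equatorial), and the anion then removes H7 from the C8 cation to give the 7-ene; the closest known reaction type is the IDPi-catalysed enantioselective proton-initiated polyene cyclisation of homofarnesol-type trienols, which ends by oxygen trapping, whereas here the chain carries an electron-poor sulfone and ends by proton loss.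

Step 4
Reactants: 5 (5R,9R,10R)-ent-drim-7-en-11-yl PT sulfone
Product: 6 (5R,9R,10R)-6-oxo-ent-drim-7-en-11-yl PT sulfone
Conditions: CrO3, 3,5-dimethylpyrazole, CH2Cl2, −20 °C
Reagents that add atoms: chromium trioxide, O=[Cr](=O)=O
Why: Chromium trioxide–dimethylpyrazole allylic oxidation attacks the only allylic ring methylene (C6), the hindered tertiary C9–H and the C17 methyl being much slower, and leaves C5, C9 and C10 untouched.

Step 5
Reactants: 6 (5R,9R,10R)-6-oxo-ent-drim-7-en-11-yl PT sulfone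
Product: 7 (5R,6S,9R,10R)-6-hydroxy-ent-drim-7-en-11-yl PT sulfone (6-OH axial, cis to C20)
Conditions: NaBH4, CeCl3·7H2O, MeOH/THF, −78 °C
Reagents that add atoms: none
Why: Luche 1,2-reduction; hydride enters from the face away from the two axial methyls (C20 and the axial C4 methyl), so the new C6–OH is axial and cis to C20 (6S).

Step 6
Reactants: 7 (5R,6S,9R,10R)-6-hydroxy-ent-drim-7-en-11-yl PT sulfone
Product: 8 (5R,6S,9S,10R)-6,17-dihydroxy-ent-drim-7-en-11-yl PT sulfone
Conditions: SeO2 (30 mol %), t-BuOOH (3 equiv), CH2Cl2, 0 °C to rt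
Reagents that add atoms: tert-butyl hydroperoxide, CC(C)(C)OO; selenium dioxide (oxygen relay), O=[Se]=O
Why: Catalytic SeO2 allylic hydroxylation (ene reaction, then 2,3-sigmatropic shift) oxidises the methyl on the more substituted alkene carbon (C17) in preference to the hindered tertiary C9–H; no stereocentre changes.

Step 7
Reactants: 8 (5R,6S,9S,10R)-6,17-dihydroxy-ent-drim-7-en-11-yl PT sulfone
Product: 9 (5R,6S,9S,10R)-6,17-diacetoxy-ent-drim-7-en-11-yl PT sulfone
Conditions: Ac2O, DMAP, pyridine, CH2Cl2, rt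
Reagents that add atoms: acetic anhydride, CC(=O)OC(C)=O
Why: DMAP-catalysed acylation esterifies the primary C17 hydroxyl and the hindered axial C6 hydroxyl without touching any stereocentre.

Step 8
Reactants: 10 racemic 2-methyl-2-vinyloxirane
Product: 11 (S)-2-(4-methoxybenzyloxy)-2-methylbut-3-en-1-ol
Conditions: Pd2(dba)3·CHCl3 (1 mol %), (R,R)-DACH-phenyl Trost ligand (3 mol %), Et3B (1 mol %), 4-methoxybenzyl alcohol, CH2Cl2, rt
Reagents that add atoms: 4-methoxybenzyl alcohol, COc1ccc(CO)cc1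
Why: Pd-catalysed dynamic kinetic asymmetric allylic etherification: zerovalent palladium opens both epoxide enantiomers to interconverting π-allyl complexes, and Et3B ties the alcohol to the freed alkoxide and delivers it to the tertiary allyl terminus inside the chiral pocket, so the C13–O bond and the (S) tertiary centre form together.

Step 9
Reactants: 11 (S)-2-(4-methoxybenzyloxy)-2-methylbut-3-en-1-ol
Product: 12 (S)-2-(4-methoxybenzyloxy)-2-methylbut-3-enal
Conditions: Dess–Martin periodinane, CH2Cl2, 0 °C to rt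
Reagents that add atoms: none
Why: Dess–Martin oxidation of the neopentyl primary alcohol; the aldehyde has no α-hydrogen, so the tertiary centre cannot epimerise.

Step 10
Reactants: 9 (5R,6S,9S,10R)-6,17-diacetoxy-ent-drim-7-en-11-yl PT sulfone; 12 (S)-2-(4-methoxybenzyloxy)-2-methylbut-3-enal
Product: 14 (5R,6S,9S,10S,11E,13S)-6,17-diacetoxy-13-(4-methoxybenzyloxy)-ent-labda-7,11,14-triene, via potassium alkoxide adduct 13 (not isolated)
Conditions: KN(SiMe3)2 added to premixed 9 and 12 (1.5 equiv), DME, −78 °C to rt; aq. NH4Cl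
Reagents that add atoms: none
Why: Julia–Kocienski olefination: the metallated sulfone adds to the non-enolisable aldehyde, and Smiles rearrangement with loss of SO2 and tetrazololate gives the E-alkene (potassium/DME conditions); C9 and C13 carry no acidic hydrogen and keep their configuration.

Step 11
Reactants: 14 (5R,6S,9S,10S,11E,13S)-6,17-diacetoxy-13-(4-methoxybenzyloxy)-ent-labda-7,11,14-triene
Product: 16 (5R,6S,9S,10S,11E,13S)-6,17-diacetoxy-ent-labda-7,11,14-trien-13-ol (target), via anisyl hemiacetal 15 (not isolated)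
Conditions: DDQ, CH2Cl2/pH 7 buffer, 0 °C
Reagents that add atoms: none
Why: Oxidative PMB ether cleavage (hydride abstraction by DDQ, water capture, hemiacetal collapse) frees the tertiary alcohol under neutral conditions that leave the acetates, the skipped diene and all stereocentres untouched.

**Compound list**

1 | (2E,6E)-farnesol | CC(C)=CCC/C(C)=C/CC/C(C)=C/CO | starting material
2 | (2E,6E)-farnesyl PT sulfide | CC(C)=CCC/C(C)=C/CC/C(C)=C/CSc1nnnn1-c1ccccc1 | intermediate
3 | (2E,6E)-farnesyl PT sulfoxide (racemic at sulfur) | CC(C)=CCC/C(C)=C/CC/C(C)=C/CS(=O)c1nnnn1-c1ccccc1 | intermediate (not isolated)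
4 | (2E,6E)-farnesyl PT sulfone | CC(C)=CCC/C(C)=C/CC/C(C)=C/CS(=O)(=O)c1nnnn1-c1ccccc1 | intermediate
5 | (5R,9R,10R)-ent-drim-7-en-11-yl PT sulfone | O=S(=O)(C[C@@H]1C(C)=CC[C@@H]2C(C)(C)CCC[C@@]12C)c3nnnn3-c4ccccc4 | intermediate
6 | (5R,9R,10R)-6-oxo-ent-drim-7-en-11-yl PT sulfone | O=S(=O)(C[C@@H]1C(C)=CC(=O)[C@@H]2C(C)(C)CCC[C@@]12C)c3nnnn3-c4ccccc4 | intermediate
7 | (5R,6S,9R,10R)-6-hydroxy-ent-drim-7-en-11-yl PT sulfone | O=S(=O)(C[C@@H]1C(C)=C[C@H](O)[C@@H]2C(C)(C)CCC[C@@]12C)c3nnnn3-c4ccccc4 | intermediate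
8 | (5R,6S,9S,10R)-6,17-dihydroxy-ent-drim-7-en-11-yl PT sulfone | O=S(=O)(C[C@@H]1C(CO)=C[C@H](O)[C@@H]2C(C)(C)CCC[C@@]12C)c3nnnn3-c4ccccc4 | intermediate
9 | (5R,6S,9S,10R)-6,17-diacetoxy-ent-drim-7-en-11-yl PT sulfone | O=S(=O)(C[C@@H]1C(COC(C)=O)=C[C@H](OC(C)=O)[C@@H]2C(C)(C)CCC[C@@]12C)c3nnnn3-c4ccccc4 | intermediate
10 | racemic 2-methyl-2-vinyloxirane (isoprene monoepoxide) | C=CC1(C)CO1 | starting material
11 | (S)-2-(4-methoxybenzyloxy)-2-methylbut-3-en-1-ol | C=C[C@](C)(OCc1ccc(OC)cc1)CO | intermediate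
12 | (S)-2-(4-methoxybenzyloxy)-2-methylbut-3-enal | C=C[C@](C)(OCc1ccc(OC)cc1)C=O | intermediate
13 | potassium alkoxide adduct of 9 and 12 (C11 sulfonyl, C12 alkoxide; new centres not defined) | C=C[C@](C)(OCc1ccc(OC)cc1)C([O-])C([C@@H]1C(COC(C)=O)=C[C@H](OC(C)=O)[C@@H]2C(C)(C)CCC[C@@]12C)S(=O)(=O)c3nnnn3-c4ccccc4.[K+] | intermediate (not isolated)
14 | (5R,6S,9S,10S,11E,13S)-6,17-diacetoxy-13-(4-methoxybenzyloxy)-ent-labda-7,11,14-triene | C=C[C@](C)(OCc1ccc(OC)cc1)/C=C/[C@@H]1C(COC(C)=O)=C[C@H](OC(C)=O)[C@@H]2C(C)(C)CCC[C@@]12C | intermediate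
15 | anisyl hemiacetal of 16 at O13 (benzylic centre not defined) | C=C[C@](C)(OC(O)c1ccc(OC)cc1)/C=C/[C@@H]1C(COC(C)=O)=C[C@H](OC(C)=O)[C@@H]2C(C)(C)CCC[C@@]12C | intermediate (not isolated)
16 | (5R,6S,9S,10S,11E,13S)-6,17-diacetoxy-ent-labda-7,11,14-trien-13-ol | C=C[C@](C)(O)/C=C/[C@@H]1C(COC(C)=O)=C[C@H](OC(C)=O)[C@@H]2C(C)(C)CCC[C@@]12C | target

**Step count and risks**

Total steps: 11. Longest linear sequence: 9 (steps 1–7, 10, 11); steps 8–9 make the side-chain aldehyde.

Steps most likely to fail: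

- **Step 3 (proposed new cyclisation).** It may give low enantiomeric excess, stop at the monocycle, or give the 8(17)- or 8-ene isomers. Fallback with known chemistry, from 4 back to 5: racemic superacid bicyclisation of 4 (ClSO3H, 2-nitropropane, −78 °C, as used for farnesyl aryl sulfones) gives 5 as a 1:1 mixture with its mirror image, (5S,9S,10S)-drim-7-en-11-yl PT sulfone F1. Preparative chromatography on a chiral stationary phase separates the two, F1 is discarded, and the route continues at 5.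

- **Step 6 (SeO2 on the free allylic alcohol).** The axial C6 alcohol may be oxidised back to the enone or rearrange under the acidic selenium species. Fallback from 7 back to 9, masking the alcohol first: acetylation of 7 (Ac2O, DMAP, pyridine) gives (5R,6S,9R,10R)-6-acetoxy-ent-drim-7-en-11-yl PT sulfone F2. SeO2/t-BuOOH then hydroxylates only C17 to give (5R,6S,9S,10R)-6-acetoxy-17-hydroxy-ent-drim-7-en-11-yl PT sulfone F3, and a second acetylation gives 9.

- **Step 10 (Julia–Kocienski in the presence of two acetates, hindered partners).** The amide base may attack or enolise the acetates, or the hindered addition may be slow. Fallback from 8 back to 14, carrying silyl ethers through the coupling: Et3SiOTf/2,6-lutidine converts 8 into (5R,6S,9S,10R)-6,17-bis(triethylsilyloxy)-ent-drim-7-en-11-yl PT sulfone F4. Julia–Kocienski olefination of F4 with 12 (KN(SiMe3)2, DME) gives (5R,6S,9S,10S,11E,13S)-13-(4-methoxybenzyloxy)-6,17-bis(triethylsilyloxy)-ent-labda-7,11,14-triene F5. HF·pyridine removes both silyl groups to give (5R,6S,9S,10S,11E,13S)-13-(4-methoxybenzyloxy)-ent-labda-7,11,14-triene-6,17-diol F6, and Ac2O/DMAP/pyridine acetylates F6 to 14.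

**Further compounds**

F1 | step 3 | (5S,9S,10S)-drim-7-en-11-yl PT sulfone (enantiomer of 5) | O=S(=O)(C[C@H]1C(C)=CC[C@H]2C(C)(C)CCC[C@]12C)c3nnnn3-c4ccccc4
F2 | step 6 | (5R,6S,9R,10R)-6-acetoxy-ent-drim-7-en-11-yl PT sulfone | O=S(=O)(C[C@@H]1C(C)=C[C@H](OC(C)=O)[C@@H]2C(C)(C)CCC[C@@]12C)c3nnnn3-c4ccccc4
F3 | step 6 | (5R,6S,9S,10R)-6-acetoxy-17-hydroxy-ent-drim-7-en-11-yl PT sulfone | O=S(=O)(C[C@@H]1C(CO)=C[C@H](OC(C)=O)[C@@H]2C(C)(C)CCC[C@@]12C)c3nnnn3-c4ccccc4
F4 | step 10 | (5R,6S,9S,10R)-6,17-bis(triethylsilyloxy)-ent-drim-7-en-11-yl PT sulfone | O=S(=O)(C[C@@H]1C(CO[Si](CC)(CC)CC)=C[C@H](O[Si](CC)(CC)CC)[C@@H]2C(C)(C)CCC[C@@]12C)c3nnnn3-c4ccccc4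
F5 | step 10 | (5R,6S,9S,10S,11E,13S)-13-(4-methoxybenzyloxy)-6,17-bis(triethylsilyloxy)-ent-labda-7,11,14-triene | C=C[C@](C)(OCc1ccc(OC)cc1)/C=C/[C@@H]1C(CO[Si](CC)(CC)CC)=C[C@H](O[Si](CC)(CC)CC)[C@@H]2C(C)(C)CCC[C@@]12C
F6 | step 10 | (5R,6S,9S,10S,11E,13S)-13-(4-methoxybenzyloxy)-ent-labda-7,11,14-triene-6,17-diol | C=C[C@](C)(OCc1ccc(OC)cc1)/C=C/[C@@H]1C(CO)=C[C@H](O)[C@@H]2C(C)(C)CCC[C@@]12C
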